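(Readings and results were generated by integration from invented constants; noise was put on by code.)

I could not read the number of chains from the north run, which shows monomer and not chains, yet the length asked for in Thursday's and Wednesday's flasks is monomer in chains divided by chains begun.

| flask | free monomer | pre-initiator | remark | time |
|---|---|---|---|---|
| north | 1 mM | 38 µM | run made earlier |  |
| Thursday's | 1.0 mM | 77 µM |  | 8.0 min |
| Wednesday's | 1.0 mM | 77 µM |  | 15 min |

north run (percent of the free monomer charged)

| time / s | monomer in chains / % | free monomer / % |
|---|---|---|
| 10.0 | 4 | 98 |
| 25.0 | 20 | 82 |
| 40.0 | 36 | 64 |
| 60.0 | 49 | 51 |
| 90.0 | 57 | 44 |

(readings scatter by 1.5 percentage points)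

- the average divides the monomer in chains by the number of chains begun, living and dead together
- what was read earlier has a scatter of 1.5 percentage points, one standard deviation
- the earlier runs do not show the number of chains; that part of a forecast is a guess
- no earlier run changes the charge of pre-initiator; that part of a forecast is a guess

1. which of the two ends with the longer chains by the average number of monomer units in a chain (chains begun, living or dead) ("neither" if they lie within 10%) (Thursday's / Wednesday's / neither)
2. average number of monomer units in a chain (chains begun, living or dead) at the end, Thursday's
3. average number of monomer units in a chain (chains begun, living or dead) at the end, Wednesday's

So I went through the inputs in turn, asking how far the length would move if each were off. The time I expected to matter little, since the north run had slowed towards a stall by its last reading at 90.0 s, well short of Thursday's 8.0 min, and time is the one setting in which the two flasks differ. The pre-initiator charge matters in full: if each unit begins one chain the length goes as its inverse, and that is a guess. The free monomer at the last reading matters through its gap to the charge, and that reading carries 1.5 percentage points of scatter. I therefore took the floor M_f, the concentration of free monomer at which uptake into chains stops (the critical concentration), as 0.440 mM, a value read from that last reading, assuming dying chains had not caused the slowing. Dividing the monomer above the floor by the charge of pre-initiator gave me a length of 7.27 in each flask.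

The forecast said neither, with 8.5 for each flask, above my figure, and a range of 6.5 to 14: “The chain count is a guess”.

The simulation gave 7.50 for Thursday's flask and 7.49 for Wednesday's, so the answer was neither.

    free monomer + initiator → living end + monomer in chains (k = 500 M⁻¹ s⁻¹)
    free monomer + living end → monomer in chains + living end, rate k2*[living end]*[free monomer] (k = 2600 M⁻¹ s⁻¹)
    monomer in chains + living end → free monomer + living end, rate k3*[living end] as long as [monomer in chains] is above zero (k = 1.10 s⁻¹)
    pre-initiator → initiator (k = 0.0160 s⁻¹)
    living end → dead end (k = 0.00630 s⁻¹)

In Thursday's flask at 8.00 min, living end 0.00627 mM and dead end 0.0707 mM add up to 0.0770 mM against a pre-initiator charge of 77 µM, of which 0.0462% is still pre-initiator, while free monomer stands at 42.3%. The same reckoning applies to a neighbouring flask, Thursday's recipe charged with 0.25 mM of free monomer, which starts below the floor of 0.440 mM that I had read, so by that reckoning it has no monomer above the floor to put into chains. At 8.00 min that flask still held 99.9% of its free monomer, with dead end at 0.0705 mM, and its average length was 0.00187.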